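**Strategy.** The quinone ring (C1=O, C2–OH, C3–side chain, C4=O, C5–OMe, C6–H) is cut into a two-carbon ynol ether (C2 and C3, already carrying the (R)-2-acetoxytridecyl chain) and a four-carbon (2-methoxyvinyl)ketene (C4, C1, C6, C5) released by photochemical Wolff rearrangement of a diazo enone. Their polarity-matched [2+2] cycloaddition forms C3–C4 and C1–C2 in one event. A 4π ring opening and 6π ring closure then join C4 to C5 and give a phenol in which C1, para to the new hydroxyl, is unsubstituted. Oxygenation at C1 and loss of a tert-butyl group complete the hydroxyquinone; (R)-epichlorohydrin supplies the stereocentre.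

Key step: step 6

Remark: ring atoms are numbered as in 2-hydroxy-5-methoxy-3-alkyl-1,4-benzoquinone; compounds 1, 2, 5, 6 and 11 are taken as commercial.

Step 1
Reactants: 1 (R)-epichlorohydrin; 2 decylmagnesium bromide
Product: 4 (R)-2-undecyloxirane, via (R)-1-chlorotridecan-2-ol 3 (not isolated)
Conditions: CuI (10 mol %), THF, −40 to 0 °C; then aq. NaOH, rt
Reagents that add atoms: none
Why: Copper-catalysed Grignard opening of the epoxide at its CH2 terminus, then Williamson closure of the chlorohydrin onto the CH2Cl carbon, moves the oxirane along the chain without touching the C–O stereocentre, so the (R) centre of 1 becomes the (R) centre of 4.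

Step 2
Reactants: 5 trichloroethylene; 6 potassium tert-butoxide
Product: 7 (E)-1-tert-butoxy-1,2-dichloroethene
Conditions: THF, −50 °C to rt
Reagents that add atoms: none
Why: Base-induced elimination to dichloroacetylene and anti addition of tert-butoxide (the addition–elimination synthesis of 1,2-dichlorovinyl ethers) should give the (E)-ether.

Step 3
Reactants: 7 (E)-1-tert-butoxy-1,2-dichloroethene; 4 (R)-2-undecyloxirane
Product: 9 (R)-1-tert-butoxypentadec-1-yn-4-ol, via lithium tert-butoxyacetylide 8 (not isolated)
Conditions: n-BuLi (2.2 equiv), THF, −78 to −40 °C; then BF3·OEt2, 4, −78 °C; aq. NaHCO3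
Reagents that add atoms: none
Why: Dehydrochlorination and chlorine–lithium exchange turn 7 into the alkoxyacetylide, which opens the BF3-activated epoxide at its unsubstituted carbon (Yamaguchi-type SN2 alkynylation), leaving the (R) centre untouched.

Step 4
Reactants: 9 (R)-1-tert-butoxypentadec-1-yn-4-ol
Product: 10 (R)-1-tert-butoxypentadec-1-yn-4-yl acetate
Conditions: Ac2O, pyridine, DMAP (cat.), CH2Cl2, 0 °C
Reagents that add atoms: acetic anhydride, CC(=O)OC(C)=O
Why: DMAP-catalysed O-acylation of the secondary alcohol runs under cold, basic conditions that the acid- and heat-sensitive ynol ether should tolerate, with retention of configuration.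

Step 5
Reactants: 11 (E)-4-methoxybut-3-en-2-one
Product: 13 (E)-1-diazo-4-methoxybut-3-en-2-one, via (E)-1,1,1-trifluoro-6-methoxyhex-5-ene-2,4-dione 12 (not isolated)
Conditions: LiN(SiMe3)2, THF, −78 °C; CF3CO2CH2CF3; 5% aq. HCl; then MsN3, Et3N, H2O, MeCN, rt
Reagents that add atoms: methanesulfonyl azide, CS(=O)(=O)N=[N+]=[N-] (2,2,2-trifluoroethyl trifluoroacetate, O=C(OCC(F)(F)F)C(F)(F)F, adds atoms to 12 only)
Why: Trifluoroacetylation of the kinetic methyl-ketone enolate activates it for Regitz diazo transfer, and retro-Claisen loss of the trifluoroacetyl group (detrifluoroacetylative diazo transfer) should give the diazo enone.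

Step 6
Reactants: 13 (E)-1-diazo-4-methoxybut-3-en-2-one; 10 (R)-1-tert-butoxypentadec-1-yn-4-yl acetate
Product: 16 (R)-1-(6-tert-butoxy-2-hydroxy-3-methoxyphenyl)tridecan-2-yl acetate, via (E)-4-methoxybuta-1,3-dien-1-one 14 (not isolated), via vinylcyclobutenone 15 (not isolated)
Conditions: 13 (1.3 equiv, in portions), ClCH2CH2Cl, hν (254 nm, low-pressure Hg lamps, quartz), rt; then 80 °C
Reagents that add atoms: none
Why: Irradiation expels N2 from 13 and Wolff rearrangement gives (2-methoxyvinyl)ketene 14, whose electrophilic carbonyl carbon (future C4) is attacked by the nucleophilic side-chain-bearing carbon of ynol ether 10 (C3) while the ketene α-carbon (C1) bonds to the tert-butoxy carbon (C2), so one [2+2] cycloaddition gives 3-alkoxy-4-vinylcyclobutenone 15 with both ring bonds C3–C4 and C1–C2 in place. Heat (or further light) then cleaves the original ketene C4–C1 bond of 15 by 4π electrocyclic opening to a dienylketene, which forms C4–C5 by 6π electrocyclisation and tautomerises to phenol 16. The closest known reaction type is the vinylketene-based aromatic annulation of α-diazo enones with alkoxy- or siloxyalkynes (Danheiser benzannulation). The four-membered ring closes by [2+2] cycloaddition and the six-membered ring by disrotatory 6π electrocyclic closure; 16 gains no stereocentre, the sp3 ring carbon of 15 is lost on aromatisation, and the remote (R)-acetate centre is not touched. The selectivity needed is regiochemical (side chain ortho and alkoxy group meta to the new hydroxyl), and it is secured by the polarisation of the ynol ether matched to that of the ketene; adding 13 in slight excess keeps 10 from surviving into the heating stage.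

Step 7
Reactants: 16 (R)-1-(6-tert-butoxy-2-hydroxy-3-methoxyphenyl)tridecan-2-yl acetate
Product: 17 (R)-1-(2-tert-butoxy-5-methoxy-3,6-dioxocyclohexa-1,4-dien-1-yl)tridecan-2-yl acetate
Conditions: O2 (1 atm), Co(salen) [Co(C16H14N2O2), divalent cobalt] (cat.), MeCN, rt
Reagents that add atoms: dioxygen, O=O
Why: Cobalt–salen-catalysed oxygenation of a 2,6-disubstituted phenol with a free para position (phenol to para-quinone oxidation) should place the second carbonyl at C1, the unsubstituted carbon para to the hydroxyl.

Step 8
Reactants: 17 (R)-1-(2-tert-butoxy-5-methoxy-3,6-dioxocyclohexa-1,4-dien-1-yl)tridecan-2-yl acetate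
Product: 18 (R)-1-(2-hydroxy-5-methoxy-3,6-dioxocyclohexa-1,4-dien-1-yl)tridecan-2-yl acetate
Conditions: CF3CO2H, CH2Cl2, 0 °C
Reagents that add atoms: none
Why: Acidolysis of the vinylogous tert-butyl ester (E1 loss of isobutene) should free the C2 hydroxyl, while the acetate, the C5 methyl ether and the stereocentre are inert to anhydrous acid.

**Compound list**

1 | (R)-epichlorohydrin [(R)-2-(chloromethyl)oxirane] | ClC[C@H]1CO1 | starting material
2 | decylmagnesium bromide | CCCCCCCCCC[Mg]Br | starting material
3 | (R)-1-chlorotridecan-2-ol | CCCCCCCCCCC[C@@H](O)CCl | intermediate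
4 | (R)-2-undecyloxirane | CCCCCCCCCCC[C@@H]1CO1 | intermediate
5 | trichloroethylene | ClC=C(Cl)Cl | starting material
6 | potassium tert-butoxide | CC(C)(C)[O-].[K+] | starting material
7 | (E)-1-tert-butoxy-1,2-dichloroethene | Cl/C=C(/Cl)OC(C)(C)C | intermediate
8 | lithium tert-butoxyacetylide | [Li]C#COC(C)(C)C | intermediate
9 | (R)-1-tert-butoxypentadec-1-yn-4-ol | CCCCCCCCCCC[C@H](CC#COC(C)(C)C)O | intermediate
10 | (R)-1-tert-butoxypentadec-1-yn-4-yl acetate | CCCCCCCCCCC[C@H](CC#COC(C)(C)C)OC(C)=O | intermediate
11 | (E)-4-methoxybut-3-en-2-one | CO/C=C/C(C)=O | starting material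
12 | (E)-1,1,1-trifluoro-6-methoxyhex-5-ene-2,4-dione | CO/C=C/C(=O)CC(=O)C(F)(F)F | intermediate
13 | (E)-1-diazo-4-methoxybut-3-en-2-one | CO/C=C/C(=O)C=[N+]=[N-] | intermediate
14 | (E)-4-methoxybuta-1,3-dien-1-one [(2-methoxyvinyl)ketene] | CO/C=C/C=C=O | intermediate
15 | (R)-1-{2-tert-butoxy-3-[(E)-2-methoxyvinyl]-4-oxocyclobut-1-en-1-yl}tridecan-2-yl acetate (both configurations at ring C3) | CCCCCCCCCCC[C@H](CC1=C(OC(C)(C)C)C(/C=C/OC)C1=O)OC(C)=O | intermediate
16 | (R)-1-(6-tert-butoxy-2-hydroxy-3-methoxyphenyl)tridecan-2-yl acetate | CCCCCCCCCCC[C@H](Cc1c(O)c(OC)ccc1OC(C)(C)C)OC(C)=O | intermediate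
17 | (R)-1-(2-tert-butoxy-5-methoxy-3,6-dioxocyclohexa-1,4-dien-1-yl)tridecan-2-yl acetate | CCCCCCCCCCC[C@H](CC1=C(OC(C)(C)C)C(=O)C=C(OC)C1=O)OC(C)=O | intermediate
18 | (R)-1-(2-hydroxy-5-methoxy-3,6-dioxocyclohexa-1,4-dien-1-yl)tridecan-2-yl acetate | CCCCCCCCCCC[C@H](CC1=C(O)C(=O)C=C(OC)C1=O)OC(C)=O | target

**Step count.** Total: 8 steps. Longest linear sequence: 6 steps (1, 3, 4, 6, 7, 8).

**Steps most likely to fail**

Step 6. The [2+2] trapping may lose out to photochemical side processes: light-induced decomposition of ynol ether 10 or of phenol 16, dimerisation of ketene 14, and acylation of the product phenol by surviving ketene. The fallback makes the same ketene in the dark by dehydration of an acid. It sets out from 13, which on silver-catalysed Wolff rearrangement in wet THF (AgO2CPh, Et3N, THF–H2O) should give (E)-4-methoxybut-3-enoic acid F1, kept as its triethylammonium salt. 2-Chloro-1-methylpyridinium iodide and Et3N in CH2Cl2 at room temperature then dehydrate it to ketene 14 in the presence of 10. The cycloadduct comes back to the route at 15, which is heated to 16 as in step 6.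

Step 3. The tert-butyl ynol ether may not survive the Lewis acid: loss of isobutene gives a ketene that the new alkoxide captures as a γ-lactone, and generation of the acetylide from 7 may be incomplete. The fallback uses the robust ethyl ynol ether and removes the ethyl group at the end by hydrolysis. It sets out from 4. Ethoxyacetylene and n-BuLi give lithium ethoxyacetylide F2, which with BF3·OEt2 should open 4 to (R)-1-ethoxypentadec-1-yn-4-ol F3. Acetylation gives (R)-1-ethoxypentadec-1-yn-4-yl acetate F4. Annulation with 13 as in step 6 passes through the 3-ethoxy-4-vinylcyclobutenone F5 to (R)-1-(6-ethoxy-2-hydroxy-3-methoxyphenyl)tridecan-2-yl acetate F6. Oxygenation as in step 7 gives the 2-ethoxyquinone F7. Dilute aqueous HClO4 in THF should then hydrolyse the vinylogous ethyl ester at C2, which the flanking side chain twists out of conjugation and so makes more labile than the C5 methyl ether. The sequence comes back at 18.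

Step 7. The electron-rich phenol may suffer over-oxidation or oxidative coupling, or oxygenate slowly next to the bulky tert-butoxy group. The fallback reverses the order of the last two operations and uses a stoichiometric radical oxidant. It sets out from 16. CF3CO2H in CH2Cl2 at 0 °C removes the tert-butyl group first to give (R)-1-(2,6-dihydroxy-3-methoxyphenyl)tridecan-2-yl acetate F8. Teuber oxidation with (KSO3)2NO in phosphate-buffered aqueous acetone, which attacks the free position para to the hindered hydroxyl, should convert it directly into the hydroxyquinone. The sequence comes back at 18.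

**Further compounds**

F1 | step 6 | (E)-4-methoxybut-3-enoic acid | CO/C=C/CC(=O)O
F2 | step 3 | lithium ethoxyacetylide | [Li]C#COCC
F3 | step 3 | (R)-1-ethoxypentadec-1-yn-4-ol | CCCCCCCCCCC[C@H](CC#COCC)O
F4 | step 3 | (R)-1-ethoxypentadec-1-yn-4-yl acetate | CCCCCCCCCCC[C@H](CC#COCC)OC(C)=O
F5 | step 3 | (R)-1-{2-ethoxy-3-[(E)-2-methoxyvinyl]-4-oxocyclobut-1-en-1-yl}tridecan-2-yl acetate | CCCCCCCCCCC[C@H](CC1=C(OCC)C(/C=C/OC)C1=O)OC(C)=O
F6 | step 3 | (R)-1-(6-ethoxy-2-hydroxy-3-methoxyphenyl)tridecan-2-yl acetate | CCCCCCCCCCC[C@H](Cc1c(O)c(OC)ccc1OCC)OC(C)=O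
F7 | step 3 | (R)-1-(2-ethoxy-5-methoxy-3,6-dioxocyclohexa-1,4-dien-1-yl)tridecan-2-yl acetate | CCCCCCCCCCC[C@H](CC1=C(OCC)C(=O)C=C(OC)C1=O)OC(C)=O
F8 | step 7 | (R)-1-(2,6-dihydroxy-3-methoxyphenyl)tridecan-2-yl acetate | CCCCCCCCCCC[C@H](Cc1c(O)c(OC)ccc1O)OC(C)=O
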